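**The flasks.** Temperature and the charge of D differ among the flasks below, and noon changes its temperature on the way.

| flask | J | D | temperature | remark | time |
|---|---|---|---|---|---|
| Sunday's | 0.020 M | 0.0090 M | −2 °C | run made earlier |  |
| Thursday's | 0.020 M | 0.036 M | 14 °C | run made earlier |  |
| noon | 0.020 M | 0.0180 M |  | at −10 °C until 25 min, from then on at 20 °C | 2.0 h |
| autumn | 0.020 M | 0.0180 M | −10 °C |  | 2.0 h |
| summer | 0.020 M | 0.0180 M | 5 °C |  | 2.0 h |
| spring | 0.020 M | 0.0180 M | 20 °C |  | 2.0 h |

| run | time / min | G / % | X / % | J / % |
|---|---|---|---|---|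
| Sunday's | 8.00 | 0.3 | 0.7 | 98.6 |
| Sunday's | 25.0 | 1.6 | 0.6 | 95.7 |
| Sunday's | 40.0 | 2.2 | 0 | 94.2 |
| Sunday's | 60.0 | 4.5 | 0.1 | 91.9 |
| Sunday's | 90.0 | 8.6 | 0.4 | 88.4 |
| Sunday's | 120 | 12.2 | 0.1 | 84.1 |
| Thursday's | 6.00 | 6.8 | 0 | 91.5 |
| Thursday's | 12.0 | 13.8 | 0 | 85.1 |
| Thursday's | 20.0 | 21.2 | 0.8 | 76.0 |
| Thursday's | 25.0 | 25.0 | 1.7 | 70.8 |
| Thursday's | 30.0 | 29.3 | 3.6 | 66.7 |
| Thursday's | 40.0 | 33.4 | 5.8 | 60.0 |

(each reading ± 0.5 percentage points)

- the best flask by share of G in all that became G or X; "all alike" if 1.5 percentage points covers them all (noon / autumn / summer / spring / all alike)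
- share of G in all that became G or X, noon
- share of G in all that became G or X, autumn
- share of G in all that became G or X, summer
- share of G in all that became G or X, spring



**Late X.** In Thursday's run X goes from 0.8% at 20.0 min to 5.8% at 40.0 min, a factor of 7.25, while G climbs from 21.2% to 33.4%. With G made at a steady pace, a first-order loss of G would give 4 over that stretch; a loss in which G meets a partner building up beside it would give 8. The ratio, read through a scatter of 0.5 percentage points, lies nearer the second, so I take it, and the rate of X goes as a loss constant times the square of G.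

**Exposure number.** This rate integrates in closed form. Call the exposure the loss constant times the concentration made (G plus X) times the time. If everything is made at the start, the share of G (the selectivity) is one over one plus the exposure. If it is made steadily, the share is the hyperbolic tangent of the root of the exposure, divided by that root. For steady making and small loss, the exposure is 3 times X over G, which on Thursday is 0.521, so the loss constant at 14 °C reads 1.66 /M/min.

**Spring's bracket.** J's loss, taken as first order in D, rises by a factor of 2.21 from Sunday's temperature to Thursday's. I assume the same steepness for X, which gives a loss constant at 20 °C of 2.24 /M/min. Thursday's pace, scaled the same way and held steady, gives my estimate of 79.2% made in spring, within the 90.0% that D's charge allows. The estimated exposure in spring is then 4.25. On this estimate, making all at once gives the lower bound, 19.0%; steady making gives the upper, 46.9%. Sunday's last reading has X 0.1% beside G 12.2%, and autumn is colder still, so I rank autumn first.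

**The forecast.** It names autumn, with noon 60%, autumn 98.5%, summer 89% and spring 55%, on the ground that “The share of G is therefore high when cold”. Its spring stands above my bracket.

**The flask.** The best is autumn: noon 39.3%, autumn 99.3%, summer 82.0%, spring 31.3%, which lies inside my bracket.

    J ⇌ Z + Q (K = 7.10 × 10⁻⁴ M, k = 0.0320 /min, Ea = 94.0 kJ/mol, ΔH = −10.0 kJ/mol)
    D + Z → G (k = 42.0 /M/min, Ea = 61.0 kJ/mol)
    Q + G → X (k = 2.10 /M/min, Ea = 49.0 kJ/mol)
    D → L (k = 0.00750 /min, Ea = 95.0 kJ/mol)
    (constants at 20 °C)

**Spring's course.** By 1.00 h in spring, J stands at 38.2% and D at 14.8% of its own charge, with G at 33.3% and Q, the partner, at 0.00721 M. By 2.00 h in spring, D is down to 1.90% of its charge while Q and G have gone on giving X, so that G stands at 21.3% and X at 46.7%. With the amount spring really made, the exposure is 3.65, and the bracket runs from 21.5% to 50.1%. The noon flask with 0.012 M of J, counted warm from 25 min, has exposure 2.03 and bracket 33.0% to 62.5%, and it gives 49.4%.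

The earlier runs and the new flask are simulated with constants of no real substance, noise included.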